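**Retrosynthetic overview**
- Feature: the fully substituted imidazole ring of the target (N1–CH3, C2–N, C4–CH(OH)Ar next to N3, C5–CH2Ar next to N1) maps onto creatinine, which already holds N1–CH3, the C2 amino nitrogen, a C5 methylene and a C4 carbonyl in that order.
- Late disconnections: the exocyclic N–C amidine bond to the imidazolidinedione ring (1-methylparabanic acid), then the carbinol C–aryl bond (enantioselective anisyl transfer to an imidazole-4-carbaldehyde, which sets the R centre).
- Middle disconnection: the C4–CHO bond, by carbonylation of the aromatising C4 enol triflate of the creatinine ring.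
- First bond made: C5–CH(aryl), by Knoevenagel condensation of creatinine with 4-hydroxybenzaldehyde, followed by hydrogenation of the arylidene.
- Ring order: no ring is closed; the imidazole ring is bought as its 4-oxo-4,5-dihydro form and becomes aromatic at the triflation, and the imidazolidinedione ring and both benzene rings are bought.

Key step: step 1

Remark: the carbinol centre of the target is R (OH > imidazol-4-yl > 4-methoxyphenyl > H); compounds 4 to 6 are racemic at C5, a centre that disappears on aromatisation; 1-methylparabanic acid is taken as a purchased reagent.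

**Step 1**
Reactants: 1 creatinine; 2 4-hydroxybenzaldehyde
Product: 3 (E)-2-amino-5-(4-hydroxybenzylidene)-1-methyl-1,5-dihydro-4H-imidazol-4-one
Conditions: NaOAc, AcOH, 118 °C
Reagents that add atoms: none
Why: Knoevenagel (aldol) condensation: acetate-assisted enolisation of creatinine at the C5 methylene, which lies between the C4 lactam carbonyl and N1, is followed by addition to the aldehyde carbonyl and E1cB loss of water, so that the one new skeletal bond is C5–CH(aryl). The closest known reaction is the long-established condensation of creatinine, hydantoins and related glycocyamidines with aromatic aldehydes in hot acetic acid with sodium acetate or in the melt. No ring is closed, because the imidazolone ring is bought with N1–CH3, the C2 amino group and the C4 carbonyl already in place, which fixes the benzyl carbon next to N1 before any bond is made. No stereocentre is formed; the alkene is expected mainly as the E isomer, with the aryl group turned away from the N1 methyl, and its geometry is erased in step 2. The selectivity needed is carbon condensation at C5 over imine or aminal formation at the 2-amino group: the acylguanidine nitrogen is a poor nucleophile, its aldehyde adducts are reversible, and only the C5 pathway ends in an irreversible dehydration to a conjugated, sparingly soluble product. A second condensation is excluded because C5 carries no hydrogen after the dehydration.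

**Step 2**
Reactants: 3 (E)-2-amino-5-(4-hydroxybenzylidene)-1-methyl-1,5-dihydro-4H-imidazol-4-one
Product: 4 2-amino-5-(4-hydroxybenzyl)-1-methyl-1,5-dihydro-4H-imidazol-4-one (racemic)
Conditions: H2 (1 atm), 10% Pd/C, MeOH/AcOH, rt
Reagents that add atoms: none
Why: Catalytic hydrogenation of the conjugated exocyclic C=C of an unsaturated lactam should be fast on palladium on carbon, while the guanidine C=N and the phenol ring are not reduced under these conditions.

**Step 3**
Reactants: 4 2-amino-5-(4-hydroxybenzyl)-1-methyl-1,5-dihydro-4H-imidazol-4-one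
Product: 5 2-amino-1-methyl-5-[4-(triisopropylsilyloxy)benzyl]-1,5-dihydro-4H-imidazol-4-one
Conditions: i-Pr3SiCl, imidazole, DMF, rt
Reagents that add atoms: chlorotriisopropylsilane, CC(C)[Si](Cl)(C(C)C)C(C)C
Why: Imidazole-promoted O-silylation of the phenol; the acylguanidine nitrogen is a much weaker nucleophile and any N–Si bond is hydrolysed on work-up, and the triisopropylsilyl ether is chosen because it should survive the amide base, the palladium step and the organozinc step yet be cleaved by fluoride without acid.

**Step 4**
Reactants: 5 2-amino-1-methyl-5-[4-(triisopropylsilyloxy)benzyl]-1,5-dihydro-4H-imidazol-4-one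
Product: 6 (E)-N,N-dimethyl-N'-{1-methyl-4-oxo-5-[4-(triisopropylsilyloxy)benzyl]-4,5-dihydro-1H-imidazol-2-yl}formimidamide
Conditions: Me2NCH(OMe)2, toluene, 60 °C
Reagents that add atoms: N,N-dimethylformamide dimethyl acetal, COC(OC)N(C)C
Why: Amidine formation by condensation of the exocyclic primary amino group with the amide acetal removes both N–H bonds, so that C5–H is the only acidic site left for step 5; the C5 methine cannot give an enaminone and the phenol is already masked against O-methylation.

**Step 5**
Reactants: 6 (E)-N,N-dimethyl-N'-{1-methyl-4-oxo-5-[4-(triisopropylsilyloxy)benzyl]-4,5-dihydro-1H-imidazol-2-yl}formimidamide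
Product: 8 2-[(E)-(dimethylaminomethylene)amino]-1-methyl-5-[4-(triisopropylsilyloxy)benzyl]-1H-imidazol-4-yl trifluoromethanesulfonate, via potassium imidazol-4-olate 7 (not isolated)
Conditions: KN(SiMe3)2, THF, −78 °C; PhNTf2, −78 to 0 °C
Reagents that add atoms: N-phenylbis(trifluoromethanesulfonimide), O=S(=O)(N(c1ccccc1)S(=O)(=O)C(F)(F)F)C(F)(F)F
Why: Proposed new method: C5–H of 6 is the only acidic hydrogen (alpha to the lactam carbonyl and to N1), so KN(SiMe3)2 should give the aromatic imidazol-4-olate 7, which PhNTf2 should sulfonylate at its hard oxygen terminus because only O-attack keeps the 6π imidazole; the closest known reactions are the O-triflation of oxazol-5(4H)-ones, oxazol-4(5H)-ones, thiazol-4(5H)-ones and pyrazol-3-ones to heteroaryl triflates, extended here to a 2-amidino-imidazol-4(5H)-one.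

**Step 6**
Reactants: 8 2-[(E)-(dimethylaminomethylene)amino]-1-methyl-5-[4-(triisopropylsilyloxy)benzyl]-1H-imidazol-4-yl trifluoromethanesulfonate
Product: 9 2-[(E)-(dimethylaminomethylene)amino]-1-methyl-5-[4-(triisopropylsilyloxy)benzyl]-1H-imidazole-4-carbaldehyde
Conditions: CO (1 atm), Et3SiH, Pd(OAc)2 (5 mol %), dppp, Et3N, DMF, 70 °C
Reagents that add atoms: carbon monoxide, [C-]#[O+]
Why: Palladium-catalysed reductive carbonylation (formylation) of an aryl triflate: oxidative addition of the C4–O triflate bond to the zerovalent palladium–dppp complex, CO insertion and hydride transfer from the silane to the acylpalladium should release the aldehyde, with Et3N taking up the triflate and the silyl ether and amidine left untouched.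

**Step 7**
Reactants: 9 2-[(E)-(dimethylaminomethylene)amino]-1-methyl-5-[4-(triisopropylsilyloxy)benzyl]-1H-imidazole-4-carbaldehyde; 10 4-methoxyphenylboronic acid
Product: 12 (R)-{2-[(E)-(dimethylaminomethylene)amino]-1-methyl-5-[4-(triisopropylsilyloxy)benzyl]-1H-imidazol-4-yl}(4-methoxyphenyl)methanol, via ethyl(4-methoxyphenyl)zinc 11 (not isolated)
Conditions: 10 (2.4 equiv), Et2Zn (7 equiv), toluene, 60 °C; then (+)-MIB (20 mol %), 9, 0 °C to rt; aq. NaHCO3
Reagents that add atoms: none
Why: Catalytic enantioselective aryl transfer to an aldehyde: boron-to-zinc exchange gives the mixed arylethylzinc 11, and the zinc alkoxide of (+)-MIB [(2R)-3-exo-morpholinoisoborneol], the antipode of the ligand that directs organozinc additions to the Si face, should deliver the anisyl group (which transfers in preference to ethyl) to the Re face of the aldehyde, which corresponds to the R carbinol because imidazol-4-yl outranks 4-methoxyphenyl.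

**Step 8**
Reactants: 12 (R)-{2-[(E)-(dimethylaminomethylene)amino]-1-methyl-5-[4-(triisopropylsilyloxy)benzyl]-1H-imidazol-4-yl}(4-methoxyphenyl)methanol
Product: 13 (R)-{2-[(E)-(dimethylaminomethylene)amino]-5-(4-hydroxybenzyl)-1-methyl-1H-imidazol-4-yl}(4-methoxyphenyl)methanol
Conditions: Bu4NF, THF, 0 °C
Reagents that add atoms: none
Why: Fluoride-induced cleavage of the aryl silyl ether; the medium is basic, so the acid-labile diarylcarbinol should keep its configuration.

**Step 9**
Reactants: 13 (R)-{2-[(E)-(dimethylaminomethylene)amino]-5-(4-hydroxybenzyl)-1-methyl-1H-imidazol-4-yl}(4-methoxyphenyl)methanol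
Product: 14 (R)-[2-amino-5-(4-hydroxybenzyl)-1-methyl-1H-imidazol-4-yl](4-methoxyphenyl)methanol
Conditions: N2H4·H2O, EtOH, 50 °C
Reagents that add atoms: none
Why: Transamidination: hydrazine adds to the formamidine carbon and the less basic 2-aminoimidazole nitrogen is expelled, a standard non-acidic removal of an N,N-dimethylformamidine that leaves the carbinol centre untouched.

**Step 10**
Reactants: 14 (R)-[2-amino-5-(4-hydroxybenzyl)-1-methyl-1H-imidazol-4-yl](4-methoxyphenyl)methanol; 15 1-methylparabanic acid
Product: 19 4-({4-[(R)-hydroxy(4-methoxyphenyl)methyl]-5-(4-hydroxybenzyl)-1-methyl-1H-imidazol-2-yl}amino)-1-methyl-1H-imidazole-2,5-dione (CNP0181743.1), via silyl imidate of 1-methylparabanic acid 16 (not isolated), via bis(trimethylsilyl) ether of the amine 17 (not isolated), via bis(trimethylsilyl) ether of the target 18 (not isolated)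
Conditions: 15, N,O-bis(trimethylsilyl)acetamide (BSA), MeCN, 80 °C; then 14, toluene, 100 °C; then THF–pH 7 phosphate buffer, rt
Reagents that add atoms: none
Why: Silylative condensation known for 2-aminoimidazoles of the naamine type: BSA turns 1-methylparabanic acid into the O-silyl imidate 16 and masks both hydroxyl groups of 14 as trimethylsilyl ethers (17), the exocyclic 2-amino nitrogen then adds to the activated C4 of 16 (the carbonyl between N3 and C5, not the one next to N–CH3) and expels trimethylsilanol to give amidine 18, and neutral hydrolysis of the two O–Si bonds should release 19 without acid that could ionise the carbinol.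

**Compound list**
1 | creatinine | CN1CC(=O)N=C1N | starting material
2 | 4-hydroxybenzaldehyde | O=Cc1ccc(O)cc1 | starting material
3 | (E)-2-amino-5-(4-hydroxybenzylidene)-1-methyl-1,5-dihydro-4H-imidazol-4-one | CN1C(N)=NC(=O)/C1=C\c1ccc(O)cc1 | intermediate
4 | 2-amino-5-(4-hydroxybenzyl)-1-methyl-1,5-dihydro-4H-imidazol-4-one (racemic) | CN1C(N)=NC(=O)C1Cc1ccc(O)cc1 | intermediate
5 | 2-amino-1-methyl-5-[4-(triisopropylsilyloxy)benzyl]-1,5-dihydro-4H-imidazol-4-one (racemic) | CN1C(N)=NC(=O)C1Cc1ccc(O[Si](C(C)C)(C(C)C)C(C)C)cc1 | intermediate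
6 | (E)-N,N-dimethyl-N'-{1-methyl-4-oxo-5-[4-(triisopropylsilyloxy)benzyl]-4,5-dihydro-1H-imidazol-2-yl}formimidamide (racemic) | CN(C)/C=N/C1=NC(=O)C(Cc2ccc(O[Si](C(C)C)(C(C)C)C(C)C)cc2)N1C | intermediate
7 | potassium 2-[(E)-(dimethylaminomethylene)amino]-1-methyl-5-[4-(triisopropylsilyloxy)benzyl]-1H-imidazol-4-olate | [K+].CN(C)/C=N/c1nc([O-])c(Cc2ccc(O[Si](C(C)C)(C(C)C)C(C)C)cc2)n1C | intermediate (not isolated)
8 | 2-[(E)-(dimethylaminomethylene)amino]-1-methyl-5-[4-(triisopropylsilyloxy)benzyl]-1H-imidazol-4-yl trifluoromethanesulfonate | CN(C)/C=N/c1nc(OS(=O)(=O)C(F)(F)F)c(Cc2ccc(O[Si](C(C)C)(C(C)C)C(C)C)cc2)n1C | intermediate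
9 | 2-[(E)-(dimethylaminomethylene)amino]-1-methyl-5-[4-(triisopropylsilyloxy)benzyl]-1H-imidazole-4-carbaldehyde | CN(C)/C=N/c1nc(C=O)c(Cc2ccc(O[Si](C(C)C)(C(C)C)C(C)C)cc2)n1C | intermediate
10 | 4-methoxyphenylboronic acid | COc1ccc(B(O)O)cc1 | starting material
11 | ethyl(4-methoxyphenyl)zinc | CC[Zn]c1ccc(OC)cc1 | intermediate (not isolated)
12 | (R)-{2-[(E)-(dimethylaminomethylene)amino]-1-methyl-5-[4-(triisopropylsilyloxy)benzyl]-1H-imidazol-4-yl}(4-methoxyphenyl)methanol | COc1ccc([C@@H](O)c2nc(/N=C/N(C)C)n(C)c2Cc2ccc(O[Si](C(C)C)(C(C)C)C(C)C)cc2)cc1 | intermediate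
13 | (R)-{2-[(E)-(dimethylaminomethylene)amino]-5-(4-hydroxybenzyl)-1-methyl-1H-imidazol-4-yl}(4-methoxyphenyl)methanol | COc1ccc([C@@H](O)c2nc(/N=C/N(C)C)n(C)c2Cc2ccc(O)cc2)cc1 | intermediate
14 | (R)-[2-amino-5-(4-hydroxybenzyl)-1-methyl-1H-imidazol-4-yl](4-methoxyphenyl)methanol | COc1ccc([C@@H](O)c2nc(N)n(C)c2Cc2ccc(O)cc2)cc1 | intermediate
15 | 1-methylparabanic acid (1-methylimidazolidine-2,4,5-trione) | CN1C(=O)NC(=O)C1=O | starting material
16 | 1-methyl-4-(trimethylsilyloxy)-1H-imidazole-2,5-dione (silyl imidate of 15) | CN1C(=O)N=C(O[Si](C)(C)C)C1=O | intermediate (not isolated)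
17 | O,O'-bis(trimethylsilyl) ether of 14 | COc1ccc([C@@H](O[Si](C)(C)C)c2nc(N)n(C)c2Cc2ccc(O[Si](C)(C)C)cc2)cc1 | intermediate (not isolated)
18 | O,O'-bis(trimethylsilyl) ether of 19 | COc1ccc([C@@H](O[Si](C)(C)C)c2nc(NC3=NC(=O)N(C)C3=O)n(C)c2Cc2ccc(O[Si](C)(C)C)cc2)cc1 | intermediate (not isolated)
19 | 4-({4-[(R)-hydroxy(4-methoxyphenyl)methyl]-5-(4-hydroxybenzyl)-1-methyl-1H-imidazol-2-yl}amino)-1-methyl-1H-imidazole-2,5-dione (CNP0181743.1) | COc1ccc([C@@H](O)c2nc(NC3=NC(=O)N(C)C3=O)n(C)c2Cc2ccc(O)cc2)cc1 | target

**Totals**
Total step count: 10. Longest linear sequence: 10 steps (1 to 19 through steps 1 to 10).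

**Steps most likely to fail**

Step 5 (aromatising O-triflation). What may go wrong: sulfonylation at N3 or at the amidine nitrogen instead of oxygen, or hydrolytic S–O cleavage of the electron-rich heteroaryl triflate during isolation. The fallback sets out from 6 and uses known chemistry: deoxybromination of the lactam carbonyl with POBr3 (MeCN, 80 °C), the classical conversion of cyclic amide and ureide carbonyls into bromoheteroarenes, should give the 4-bromoimidazole F1. Bromine–lithium exchange with n-BuLi (THF, −78 °C; C2 is blocked, so no ring deprotonation competes) should give the 4-lithioimidazole F2, which is quenched with DMF. The fallback comes back to the route at aldehyde 9, so that steps 5 and 6 are both bypassed.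

Step 7 (enantioselective anisyl transfer). What may go wrong: erosion of enantioselectivity through an uncatalysed addition assisted by chelation of zinc between N3 and the aldehyde oxygen, through catalysis by the product zinc alkoxide, and through competing ethyl transfer. The fallback sets out from 9 and replaces aryl transfer by catalyst-controlled ketone reduction. Addition of 4-MeOC6H4MgBr (THF, −78 to 0 °C) should give the racemic carbinol F3, and oxidation with MnO2 (CH2Cl2, rt) the diaryl ketone F4. Asymmetric transfer hydrogenation with RuCl(TsDPEN)(p-cymene) and HCO2Na in H2O/MeOH at 40 °C, the catalyst antipode being chosen in a test run so that hydride reaches the face leading to R, should then differentiate the coplanar anisyl ring from the twisted, 5-substituted imidazolyl ring. The fallback comes back to the route at 12.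

Step 10 (silylative condensation). What may go wrong: ionisation of the doubly activated benzylic C–O bond in the hot silylating medium, leading to loss of configurational purity, Friedel–Crafts closure onto the neighbouring benzyl ring or elimination. The fallback sets out from 13 and carries the carbinol carbon through the thermal step at the ketone oxidation level, so that the stereocentre is created last. MnO2 (CH2Cl2/THF, rt) should oxidise the activated carbinol to the phenolic ketone F5. Conc. aq. NH3 in MeOH (50 °C; hydrazine is avoided because of the ketone) should remove the formamidine to give the amino ketone F6. Condensation with 15 under the conditions of step 10, by way of 16, the O-trimethylsilyl ether F7 of the amino ketone and the silylated keto amidine F8, should give the keto amidine F9. Asymmetric transfer hydrogenation of F9 with HCO2Na and the RuCl(TsDPEN)(p-cymene) enantiomer that delivers the R carbinol (H2O/MeOH, 40 °C) then comes back to the route at the target 19.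

**Further compounds**
F1 | step 5 | (E)-N'-{4-bromo-1-methyl-5-[4-(triisopropylsilyloxy)benzyl]-1H-imidazol-2-yl}-N,N-dimethylformimidamide | CN(C)/C=N/c1nc(Br)c(Cc2ccc(O[Si](C(C)C)(C(C)C)C(C)C)cc2)n1C
F2 | step 5 | {2-[(E)-(dimethylaminomethylene)amino]-1-methyl-5-[4-(triisopropylsilyloxy)benzyl]-1H-imidazol-4-yl}lithium | [Li]c1nc(/N=C/N(C)C)n(C)c1Cc1ccc(O[Si](C(C)C)(C(C)C)C(C)C)cc1
F3 | step 7 | racemic {2-[(E)-(dimethylaminomethylene)amino]-1-methyl-5-[4-(triisopropylsilyloxy)benzyl]-1H-imidazol-4-yl}(4-methoxyphenyl)methanol | COc1ccc(C(O)c2nc(/N=C/N(C)C)n(C)c2Cc2ccc(O[Si](C(C)C)(C(C)C)C(C)C)cc2)cc1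
F4 | step 7 | {2-[(E)-(dimethylaminomethylene)amino]-1-methyl-5-[4-(triisopropylsilyloxy)benzyl]-1H-imidazol-4-yl}(4-methoxyphenyl)methanone | COc1ccc(C(=O)c2nc(/N=C/N(C)C)n(C)c2Cc2ccc(O[Si](C(C)C)(C(C)C)C(C)C)cc2)cc1
F5 | step 10 | {2-[(E)-(dimethylaminomethylene)amino]-5-(4-hydroxybenzyl)-1-methyl-1H-imidazol-4-yl}(4-methoxyphenyl)methanone | COc1ccc(C(=O)c2nc(/N=C/N(C)C)n(C)c2Cc2ccc(O)cc2)cc1
F6 | step 10 | [2-amino-5-(4-hydroxybenzyl)-1-methyl-1H-imidazol-4-yl](4-methoxyphenyl)methanone | COc1ccc(C(=O)c2nc(N)n(C)c2Cc2ccc(O)cc2)cc1
F7 | step 10 | {2-amino-1-methyl-5-[4-(trimethylsilyloxy)benzyl]-1H-imidazol-4-yl}(4-methoxyphenyl)methanone | COc1ccc(C(=O)c2nc(N)n(C)c2Cc2ccc(O[Si](C)(C)C)cc2)cc1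
F8 | step 10 | 4-({4-(4-methoxybenzoyl)-1-methyl-5-[4-(trimethylsilyloxy)benzyl]-1H-imidazol-2-yl}amino)-1-methyl-1H-imidazole-2,5-dione | COc1ccc(C(=O)c2nc(NC3=NC(=O)N(C)C3=O)n(C)c2Cc2ccc(O[Si](C)(C)C)cc2)cc1
F9 | step 10 | 4-{[5-(4-hydroxybenzyl)-4-(4-methoxybenzoyl)-1-methyl-1H-imidazol-2-yl]amino}-1-methyl-1H-imidazole-2,5-dione | COc1ccc(C(=O)c2nc(NC3=NC(=O)N(C)C3=O)n(C)c2Cc2ccc(O)cc2)cc1
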